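**Plan**
1. Cuts: the C3′–C4′ single bond between the two sp2 CH carbons of the (2′E,4′E)-diene gives a ring alkenylboronate and a C10 (E)-alkenyl iodide. The ring C4–O and C6–O bonds lead back to (S)-carvone. The iodide C1=C2 (Takai) and C4=C5 (Wittig) bonds lead back to methyl (S)-3-hydroxy-2-methylpropanoate.
2. Enabling feature: ring C1–C6, the C2 methyl, the C5 stereocentre and the C(CH3)= carbon on C5 are the carvone skeleton. Its isopropenyl group is a 1,1-disubstituted alkene whose =CH2 end is the only unhindered, non-conjugated alkene terminus, so it can be exchanged for an (E)-CH–B(pin) unit and coupled. Nine of the ten carvone carbons stay; the methylene carbon is replaced in the metathesis.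
3. Forward: C6–OH by α′-enolate hydroxylation, silylation, C4–OH by vinylogous Rubottom oxidation, Mitsunobu inversion with acetic acid, cross-metathesis to the boronate (steps 1–5). The iodide takes six steps (6–11). Suzuki union (12) and desilylation (13) follow. No ring is formed; the chain is joined at the diene.
4. Stereochemistry: ring C5 comes from carvone. Both ring oxygens enter anti to the isopropenyl group, then C4 is inverted by SN2 to the cis acetate. C6′ comes from the hydroxy ester. 7′Z comes from the Wittig step, 4′E from the Takai step and 2′E from thermodynamic control in the metathesis; both E alkenes are retained in the coupling.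

Key step: step 12

Assumption: the drawn descriptors are taken as absolute (acetate cis and hydroxyl trans to the side chain on the ring; chain 6′R, 2′E,4′E,7′Z). Ring atoms are numbered C1 (C=O), C2 (C–CH3), C3, C4 (OAc), C5 (side chain), C6 (OH); chain atoms carry primes, with C2′ on the ring.

**Route**

Step 1
Reactants: 1 (S)-(+)-carvone
Product: 3 (5R,6R)-6-hydroxy-2-methyl-5-(prop-1-en-2-yl)cyclohex-2-en-1-one, via sodium α′-enolate 2 (not isolated)
Conditions: NaHMDS, THF, −78 °C; then 2-(phenylsulfonyl)-3-phenyloxaziridine, −78 °C; AcOH quench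
Reagents that add atoms: 2-(phenylsulfonyl)-3-phenyloxaziridine (Davis reagent), O=S(=O)(c1ccccc1)N1OC1c1ccccc1 (one oxygen atom)
Why: Kinetic deprotonation at the α′-CH2 gives the cross-conjugated enolate, which the N-sulfonyloxaziridine should hydroxylate (Davis enolate oxidation) on the face opposite the adjacent isopropenyl group, giving the trans, diequatorial α-hydroxy ketone that is also the thermodynamically preferred epimer.

Step 2
Reactants: 3 (5R,6R)-6-hydroxy-2-methyl-5-(prop-1-en-2-yl)cyclohex-2-en-1-one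
Product: 4 (5R,6R)-6-[(tert-butyldimethylsilyl)oxy]-2-methyl-5-(prop-1-en-2-yl)cyclohex-2-en-1-one
Conditions: TBSCl, imidazole, DMAP (cat.), DMF, rt
Reagents that add atoms: tert-butyldimethylsilyl chloride, CC(C)(C)[Si](C)(C)Cl
Why: Standard silylation of a secondary alcohol; the ether blocks the ketol for the base and oxidant of step 3 and makes the remaining C6–H tertiary and hindered.

Step 3
Reactants: 4 (5R,6R)-6-[(tert-butyldimethylsilyl)oxy]-2-methyl-5-(prop-1-en-2-yl)cyclohex-2-en-1-one
Product: 8 (4R,5S,6R)-6-[(tert-butyldimethylsilyl)oxy]-4-hydroxy-2-methyl-5-(prop-1-en-2-yl)cyclohex-2-en-1-one, via potassium dienolate 5 (not isolated), via triethylsilyl dienol ether 6 (not isolated), via vinyl epoxide 7 (not isolated)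
Conditions: KHMDS (0.95 equiv), THF, −78 → −40 °C; TESCl, −78 °C; then DMDO, acetone/CH2Cl2, −78 °C; AcOH–H2O–THF work-up
Reagents that add atoms: dimethyldioxirane, CC1(C)OO1 (the C4 oxygen); chlorotriethylsilane, CC[Si](CC)(CC)Cl (silyl group carried only by 6 and 7)
Why: Under equilibrating conditions the bulky base should remove a γ-hydrogen at C4 instead of the hindered tertiary C6–H to give the linearly conjugated dienolate, which is O-silylated; the dioxirane then epoxidises the terminal C3=C4 bond (largest HOMO coefficient at the γ-carbon) from the face opposite the adjacent isopropenyl group, and collapse of the silyloxy vinyl epoxide on work-up gives the γ-hydroxy enone with the 4-OH trans to the isopropenyl group (vinylogous Rubottom oxidation).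

Step 4
Reactants: 8 (4R,5S,6R)-6-[(tert-butyldimethylsilyl)oxy]-4-hydroxy-2-methyl-5-(prop-1-en-2-yl)cyclohex-2-en-1-one
Product: 9 (1S,5R,6S)-5-[(tert-butyldimethylsilyl)oxy]-3-methyl-4-oxo-6-(prop-1-en-2-yl)cyclohex-2-en-1-yl acetate
Conditions: PPh3, DIAD, AcOH, toluene/THF, −20 °C → rt
Reagents that add atoms: acetic acid, CC(=O)O
Why: Mitsunobu reaction: the allylic C4 alcohol is activated as its alkoxyphosphonium ion and displaced by acetate in an SN2 step with inversion, which sets the acetoxy group cis to the isopropenyl group and installs the ester in the same operation; the fully substituted α-carbon disfavours SN2′.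

Step 5
Reactants: 9 (1S,5R,6S)-5-[(tert-butyldimethylsilyl)oxy]-3-methyl-4-oxo-6-(prop-1-en-2-yl)cyclohex-2-en-1-yl acetate
Product: 10 (1S,5R,6S)-5-[(tert-butyldimethylsilyl)oxy]-3-methyl-4-oxo-6-[(1E)-1-(4,4,5,5-tetramethyl-1,3,2-dioxaborolan-2-yl)prop-1-en-2-yl]cyclohex-2-en-1-yl acetate
Conditions: vinylboronic acid pinacol ester (excess), Hoveyda–Grubbs II (cat.), CH2Cl2, 40 °C, argon sweep
Reagents that add atoms: 2-ethenyl-4,4,5,5-tetramethyl-1,3,2-dioxaborolane, C=CB1OC(C)(C)C(C)(C)O1 (the CH–B(pin) unit)
Why: Olefin cross-metathesis of a 1,1-disubstituted alkene with a vinylboronate to a trisubstituted alkenylboronate; the ruthenium boryl-carbene adds to the free =CH2 terminus, ethene is lost, the electron-poor trisubstituted enone alkene is inert, and reversibility should place boron trans to the bulky ring carbon (E).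

Step 6
Reactants: 11 methyl (S)-3-hydroxy-2-methylpropanoate
Product: 12 methyl (S)-3-[(tert-butyldimethylsilyl)oxy]-2-methylpropanoate
Conditions: TBSCl, imidazole, CH2Cl2, 0 °C → rt
Reagents that add atoms: tert-butyldimethylsilyl chloride, CC(C)(C)[Si](C)(C)Cl
Why: Standard silylation of the primary alcohol; it protects the arm that later becomes the alkenyl iodide.

Step 7
Reactants: 12 methyl (S)-3-[(tert-butyldimethylsilyl)oxy]-2-methylpropanoate
Product: 13 (S)-3-[(tert-butyldimethylsilyl)oxy]-2-methylpropanal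
Conditions: DIBAL-H, CH2Cl2, −78 °C; aq. potassium sodium tartrate
Reagents that add atoms: none
Why: Partial ester reduction: at −78 °C the aluminium hemiacetal is stable and releases the aldehyde only on work-up, so the α-stereocentre is not exposed to base.

Step 8
Reactants: 13 (S)-3-[(tert-butyldimethylsilyl)oxy]-2-methylpropanal; 14 (3-methylbutyl)triphenylphosphonium bromide
Product: 16 tert-butyl{[(2R,3Z)-2,6-dimethylhept-3-en-1-yl]oxy}dimethylsilane, via phosphorus ylide 15 (not isolated)
Conditions: 14, NaHMDS, THF, 0 °C; then 13, −78 °C → rt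
Reagents that add atoms: none
Why: Wittig olefination with a lithium-free, non-stabilised ylide under kinetic control should give the Z-alkene through the cis-oxaphosphetane, and the fast addition at −78 °C leaves the α-stereocentre intact.

Step 9
Reactants: 16 tert-butyl{[(2R,3Z)-2,6-dimethylhept-3-en-1-yl]oxy}dimethylsilane
Product: 17 (2R,3Z)-2,6-dimethylhept-3-en-1-ol
Conditions: TBAF, THF, 0 °C → rt
Reagents that add atoms: none
Why: Fluoride-mediated cleavage of the Si–O bond, with no group present that is sensitive to fluoride.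

Step 10
Reactants: 17 (2R,3Z)-2,6-dimethylhept-3-en-1-ol
Product: 18 (2R,3Z)-2,6-dimethylhept-3-enal
Conditions: Dess–Martin periodinane, CH2Cl2, 0 °C; cold aq. NaHCO3/Na2S2O3; used at once
Reagents that add atoms: none
Why: Dess–Martin oxidation is close to neutral, so the β,γ-unsaturated α-methyl aldehyde should form without epimerisation or migration of the alkene into conjugation if it is used directly.

Step 11
Reactants: 18 (2R,3Z)-2,6-dimethylhept-3-enal
Product: 19 (1E,3R,4Z)-1-iodo-3,7-dimethylocta-1,4-diene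
Conditions: CrCl2, CHI3, THF, 0 °C, dark
Reagents that add atoms: iodoform, IC(I)I (the CHI unit)
Why: Takai olefination: the geminal dichromium species from iodoform adds to the aldehyde and eliminates to the E-alkenyl iodide under non-basic conditions that should spare the labile α-stereocentre and the Z-alkene.

Step 12
Reactants: 10 (1S,5R,6S)-5-[(tert-butyldimethylsilyl)oxy]-3-methyl-4-oxo-6-[(1E)-1-(4,4,5,5-tetramethyl-1,3,2-dioxaborolan-2-yl)prop-1-en-2-yl]cyclohex-2-en-1-yl acetate; 19 (1E,3R,4Z)-1-iodo-3,7-dimethylocta-1,4-diene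
Product: 20 (1S,5R,6S)-5-[(tert-butyldimethylsilyl)oxy]-6-[(2E,4E,6R,7Z)-6,10-dimethylundeca-2,4,7-trien-2-yl]-3-methyl-4-oxocyclohex-2-en-1-yl acetate
Conditions: Pd(PPh3)4 (cat.), TlOEt, degassed THF/H2O (3:1), rt, dark
Reagents that add atoms: none
Why: Pd(0) inserts into the C–I bond of 19 with retention of the E geometry, the alkenyl group of 10 is transferred from the ethoxide-activated boronate to palladium, and reductive elimination forms the C3′–C4′ bond of the diene. The closest known reaction type is the Suzuki–Miyaura alkenyl–alkenyl coupling of an alkenyl pinacol boronate with an alkenyl iodide under thallium(I) base acceleration. No ring is closed and no stereocentre is created; the 2′E geometry comes from 10 and the 4′E geometry from 19, both transferred with retention. The step needs chemoselectivity for the alkenyl iodide beside the enone, the allylic acetate (a possible π-allyl precursor) and the α-silyloxy ketone, and it needs the bis-allylic C6′ centre and the 7′Z alkene to stay untouched. The fast oxidative addition of the C(sp2)–I bond at room temperature, the absence of any leaving group or acidic C–H next to C6′, and the short exposure to a mild base should secure this.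

Step 13
Reactants: 20 (1S,5R,6S)-5-[(tert-butyldimethylsilyl)oxy]-6-[(2E,4E,6R,7Z)-6,10-dimethylundeca-2,4,7-trien-2-yl]-3-methyl-4-oxocyclohex-2-en-1-yl acetate
Product: 21 (1S,5R,6R)-6-[(2E,4E,6R,7Z)-6,10-dimethylundeca-2,4,7-trien-2-yl]-5-hydroxy-3-methyl-4-oxocyclohex-2-en-1-yl acetate
Conditions: HF·pyridine, pyridine, THF, 0 °C → rt
Reagents that add atoms: none
Why: Buffered fluoride cleaves the Si–O bond of the α-silyloxy ketone and should leave the acetate, the enone and the triene untouched, since the medium is neither basic enough for acyl cleavage nor acidic enough to ionise the allylic ester.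

**Compound list**
1 | (S)-(+)-carvone, (5S)-2-methyl-5-(prop-1-en-2-yl)cyclohex-2-en-1-one | CC1=CC[C@@H](CC1=O)C(C)=C | starting material
2 | sodium (3S)-6-methyl-3-(prop-1-en-2-yl)cyclohexa-1,5-dien-1-olate (α′-enolate of 1) | [Na+].[O-]C1=C[C@@H](C(C)=C)CC=C1C | intermediate (not isolated)
3 | (5R,6R)-6-hydroxy-2-methyl-5-(prop-1-en-2-yl)cyclohex-2-en-1-one | C1C=C(C)C(=O)[C@H](O)[C@H]1C(C)=C | intermediate
4 | (5R,6R)-6-[(tert-butyldimethylsilyl)oxy]-2-methyl-5-(prop-1-en-2-yl)cyclohex-2-en-1-one | C1C=C(C)C(=O)[C@H](O[Si](C)(C)C(C)(C)C)[C@H]1C(C)=C | intermediate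
5 | potassium (5R,6R)-6-[(tert-butyldimethylsilyl)oxy]-2-methyl-5-(prop-1-en-2-yl)cyclohexa-1,3-dien-1-olate | [K+].[O-]C1=C(C)C=C[C@H](C(C)=C)[C@H]1O[Si](C)(C)C(C)(C)C | intermediate (not isolated)
6 | (5R,6R)-6-[(tert-butyldimethylsilyl)oxy]-2-methyl-5-(prop-1-en-2-yl)-1-[(triethylsilyl)oxy]cyclohexa-1,3-diene | CC[Si](CC)(CC)OC1=C(C)C=C[C@H](C(C)=C)[C@H]1O[Si](C)(C)C(C)(C)C | intermediate (not isolated)
7 | (3R,4S,5S,6R)-6-[(tert-butyldimethylsilyl)oxy]-3,4-epoxy-2-methyl-5-(prop-1-en-2-yl)-1-[(triethylsilyl)oxy]cyclohex-1-ene (epoxide anti to the isopropenyl group) | CC[Si](CC)(CC)OC1=C(C)[C@H]2O[C@H]2[C@H](C(C)=C)[C@H]1O[Si](C)(C)C(C)(C)C | intermediate (not isolated)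
8 | (4R,5S,6R)-6-[(tert-butyldimethylsilyl)oxy]-4-hydroxy-2-methyl-5-(prop-1-en-2-yl)cyclohex-2-en-1-one | O[C@@H]1C=C(C)C(=O)[C@H](O[Si](C)(C)C(C)(C)C)[C@H]1C(C)=C | intermediate
9 | (1S,5R,6S)-5-[(tert-butyldimethylsilyl)oxy]-3-methyl-4-oxo-6-(prop-1-en-2-yl)cyclohex-2-en-1-yl acetate | CC(=O)O[C@H]1C=C(C)C(=O)[C@H](O[Si](C)(C)C(C)(C)C)[C@H]1C(C)=C | intermediate
10 | (1S,5R,6S)-5-[(tert-butyldimethylsilyl)oxy]-3-methyl-4-oxo-6-[(1E)-1-(4,4,5,5-tetramethyl-1,3,2-dioxaborolan-2-yl)prop-1-en-2-yl]cyclohex-2-en-1-yl acetate | CC(=O)O[C@H]1C=C(C)C(=O)[C@H](O[Si](C)(C)C(C)(C)C)[C@H]1/C(C)=C/B1OC(C)(C)C(C)(C)O1 | intermediate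
11 | methyl (S)-3-hydroxy-2-methylpropanoate | C[C@@H](CO)C(=O)OC | starting material
12 | methyl (S)-3-[(tert-butyldimethylsilyl)oxy]-2-methylpropanoate | C[C@@H](CO[Si](C)(C)C(C)(C)C)C(=O)OC | intermediate
13 | (S)-3-[(tert-butyldimethylsilyl)oxy]-2-methylpropanal | C[C@@H](CO[Si](C)(C)C(C)(C)C)C=O | intermediate
14 | (3-methylbutyl)triphenylphosphonium bromide | CC(C)CC[P+](c1ccccc1)(c1ccccc1)c1ccccc1.[Br-] | starting material
15 | (3-methylbutylidene)triphenylphosphorane | CC(C)CC=P(c1ccccc1)(c1ccccc1)c1ccccc1 | intermediate (not isolated)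
16 | tert-butyl{[(2R,3Z)-2,6-dimethylhept-3-en-1-yl]oxy}dimethylsilane | C[C@@H](CO[Si](C)(C)C(C)(C)C)/C=C\CC(C)C | intermediate
17 | (2R,3Z)-2,6-dimethylhept-3-en-1-ol | C[C@@H](CO)/C=C\CC(C)C | intermediate
18 | (2R,3Z)-2,6-dimethylhept-3-enal | C[C@@H](C=O)/C=C\CC(C)C | intermediate
19 | (1E,3R,4Z)-1-iodo-3,7-dimethylocta-1,4-diene | I/C=C/[C@H](C)/C=C\CC(C)C | intermediate
20 | (1S,5R,6S)-5-[(tert-butyldimethylsilyl)oxy]-6-[(2E,4E,6R,7Z)-6,10-dimethylundeca-2,4,7-trien-2-yl]-3-methyl-4-oxocyclohex-2-en-1-yl acetate | CC(=O)O[C@H]1C=C(C)C(=O)[C@H](O[Si](C)(C)C(C)(C)C)[C@H]1/C(C)=C/C=C/[C@H](C)/C=C\CC(C)C | intermediate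
21 | (1S,5R,6R)-6-[(2E,4E,6R,7Z)-6,10-dimethylundeca-2,4,7-trien-2-yl]-5-hydroxy-3-methyl-4-oxocyclohex-2-en-1-yl acetate | CC(=O)O[C@H]1C=C(C)C(=O)[C@H](O)[C@H]1/C(C)=C/C=C/[C@H](C)/C=C\CC(C)C | target

**Totals**
Total step count: 13. Longest linear sequence: 8 steps (11 → 21, steps 6–13); the carvone branch is 7 steps (steps 1–5, 12, 13).

**Steps most likely to fail**

Step 3. What may go wrong: silylation of the α′-enolate at C6 instead of the γ-dienolate, oxygen transfer to the C1=C2 enol-ether bond (α-hydroxylation), or attack from the isopropenyl face. The fallback sets out from 4. A copper(II)-catalysed aerobic γ-oxidation (Cu(OTf)2 cat., 1,1,3,3-tetramethylguanidine, air, THF, rt) of the equilibrating dienolate should take up dioxygen at C4 and give the γ-hydroperoxide (4R,5S,6R)-6-[(tert-butyldimethylsilyl)oxy]-4-hydroperoxy-2-methyl-5-(prop-1-en-2-yl)cyclohex-2-en-1-one F1. Reduction with PPh3 in the same flask would come back to the route at 8. This replaces the preformed silyl dienol ether and the electrophilic epoxidation by capture of dioxygen at the γ-carbon.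

Step 5. What may go wrong: slow turnover at the α-branched, doubly flanked 1,1-disubstituted alkene with decay of the catalyst, and incomplete control of the alkene geometry. The fallback sets out from 9. A palladium-catalysed boryl-Heck reaction (Pd(0)/bulky monophosphine, B-chlorocatecholborane, tertiary amine, LiOTf, PhCF3, 70 °C) proceeds by syn-borylpalladation of the =CH2 terminus and β-hydride elimination, keeps the original methylene carbon, and should give the catechol boronate (1S,5R,6S)-6-[(1E)-1-(1,3,2-benzodioxaborol-2-yl)prop-1-en-2-yl]-5-[(tert-butyldimethylsilyl)oxy]-3-methyl-4-oxocyclohex-2-en-1-yl acetate F2. Transesterification with pinacol in the same flask would come back to the route at 10.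

Step 4. What may go wrong: slow SN2 displacement at the flanked allylic carbinol, so that elimination towards the dienone (and on to the phenol) or incomplete inversion competes. The fallback sets out from 8. Oxidation with Dess–Martin periodinane would give the ene-1,4-dione (5R,6R)-6-[(tert-butyldimethylsilyl)oxy]-2-methyl-5-(prop-1-en-2-yl)cyclohex-2-ene-1,4-dione F3. Luche reduction (NaBH4, CeCl3·7H2O, MeOH, −78 °C) of the less hindered C4 carbonyl from the face opposite the isopropenyl group should give the cis alcohol (4S,5S,6R)-6-[(tert-butyldimethylsilyl)oxy]-4-hydroxy-2-methyl-5-(prop-1-en-2-yl)cyclohex-2-en-1-one F4. Acetylation (Ac2O, pyridine, DMAP) would come back to the route at 9; the C4 centre is then set by hydride delivery instead of substitution.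

**Further compounds**
F1 | step 3 | (4R,5S,6R)-6-[(tert-butyldimethylsilyl)oxy]-4-hydroperoxy-2-methyl-5-(prop-1-en-2-yl)cyclohex-2-en-1-one | OO[C@@H]1C=C(C)C(=O)[C@H](O[Si](C)(C)C(C)(C)C)[C@H]1C(C)=C
F2 | step 5 | (1S,5R,6S)-6-[(1E)-1-(1,3,2-benzodioxaborol-2-yl)prop-1-en-2-yl]-5-[(tert-butyldimethylsilyl)oxy]-3-methyl-4-oxocyclohex-2-en-1-yl acetate | CC(=O)O[C@H]1C=C(C)C(=O)[C@H](O[Si](C)(C)C(C)(C)C)[C@H]1/C(C)=C/B1Oc2ccccc2O1
F3 | step 4 | (5R,6R)-6-[(tert-butyldimethylsilyl)oxy]-2-methyl-5-(prop-1-en-2-yl)cyclohex-2-ene-1,4-dione | O=C1C=C(C)C(=O)[C@H](O[Si](C)(C)C(C)(C)C)[C@H]1C(C)=C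
F4 | step 4 | (4S,5S,6R)-6-[(tert-butyldimethylsilyl)oxy]-4-hydroxy-2-methyl-5-(prop-1-en-2-yl)cyclohex-2-en-1-one | O[C@H]1C=C(C)C(=O)[C@H](O[Si](C)(C)C(C)(C)C)[C@H]1C(C)=C
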